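It is easy to double the catalyst and double the loss in your head, and the runs warn against it.

common to all: left-handed substrate 0.20 M; right-handed substrate 0.20 M; gas 8.6 mM (held)
- south: free catalyst 11 mM; added ligand 99 mM; run made earlier
- north: free catalyst 44 mM; added ligand 99 mM; run made earlier
- south-east: free catalyst 22 mM; added ligand 150 mM; run made earlier
- flask: free catalyst 22 mM; added ligand 99 mM; time 30 h

| run | time / h | left-handed substrate / % | right-handed substrate / % |
|---|---|---|---|
| south | 4.00 | 49.2 | 50.1 |
| south | 8.00 | 47.7 | 50.2 |
| south | 12.0 | 46.1 | 49.5 |
| south | 15.0 | 45.1 | 48.5 |
| south | 20.0 | 44.2 | 49.7 |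
| south | 25.0 | 42.6 | 49.1 |
| south | 30.0 | 42.0 | 48.3 |
| north | 4.00 | 46.3 | 49.8 |
| north | 8.00 | 42.6 | 48.5 |
| north | 12.0 | 39.9 | 48.1 |
| north | 15.0 | 37.6 | 48.1 |
| north | 20.0 | 34.1 | 47.2 |
| north | 25.0 | 32.9 | 46.5 |
| north | 30.0 | 30.0 | 46.0 |
| south-east | 2.50 | 48.6 | 49.6 |
| south-east | 5.00 | 47.6 | 49.3 |
| south-east | 8.00 | 45.1 | 49.8 |
| south-east | 15.0 | 42.8 | 48.7 |
| south-east | 30.0 | 38.0 | 48.1 |

(scatter of a reading: 0.5 percentage points)

- free catalyst is single-handed; left-handed substrate and right-handed substrate are mirror images of each other, charged as a racemate, each of them at the stated concentration
- at the start none of the gas is in solution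
- an excess is the difference of the two amounts in percent of their sum
- an excess is below zero if the other one leads

- part of the left-handed substrate and right-handed substrate charged together that has reacted at 30 h
- excess of left-handed product over right-handed product in the product at 30 h
- excess of right-handed substrate over left-handed substrate among what is left of the two at 30 h

Two chemists dispute the flask. Both measure loss the same way: the log of the left-handed substrate's starting share over its reading at 30 h. South, with the flask's 99 mM of added ligand, gives 0.174. North, with the same ligand, gives 0.511.

The first chemist says each catalyst works alike, so loss follows [free catalyst]. Doubling south then leaves 35.3% left-handed substrate in the flask.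

The second points out that north has 4.00 times south's catalyst but only 2.94 times its loss. She also writes a balance for the gas. North's reacted substrate comes to 96.0 mM by 30 h, more than the saturation of 8.6 mM. If the reaction takes up gas, dissolved gas must be replaced as it is used, and more catalyst may pull its level down.

I side with her and carry one number: the apparent order in catalyst, the log of the loss ratio over the log of the catalyst ratio, 0.775. Scaling south by it, my reckoning leaves 37.1% left-handed substrate in the flask.

The forecast, on the second chemist's side, reasons that “fourfold catalyst gives only about threefold rate” and gives 15.4% reacted, product excess 69% and substrate excess 12.5%.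

The flask gives 15.3% reacted, product excess 77.3% and substrate excess 12.8%, with 36.9% left-handed substrate at 30.0 h. Its reagent stands at 0.00739 M, below saturation.

    reagent + free catalyst + left-handed substrate → free catalyst + left-handed product (k = 98.0 /M²/h)
    reagent + free catalyst + right-handed substrate → free catalyst + right-handed product (k = 11.0 /M²/h)
    left-handed substrate ⇌ right-handed substrate (k = 0.00260 /h)
    reagent + free catalyst → spent catalyst (k = 1.20 /M/h)
    free catalyst + added ligand ⇌ idle complex (K = 13.0 /M, k = 0.170 /M/h)
    gas ⇌ reagent, rate k6*(csat - [reagent]) (kL = 1.30 /h)

The neighbour flask is like this one but has 0.013 M of free catalyst. From south, the order leaves 41.0% left-handed substrate at 30 h, and plain proportion leaves 40.7%. They differ by 0.31 percentage points, less than the scatter of 0.5 points. For the neighbour flask, the first chemist's view serves as well as the order. The neighbour's reagent stands at 0.00779 M, above the flask's 0.00739 M. The neighbour flask ends with 41.3% left-handed substrate and 10.2% reacted.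

The data are calculated for substances that don't exist.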